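**Retrosynthetic overview**
- Target 17 ⇐ diol 15 (double angeloylation) ⇐ silyl-protected enedione 13 (CBS reduction sets C9, then desilylation).
- 13 ⇐ cycloheptane-1,4-dione 11: the five-membered ring closes last, C10 (nucleophile) onto C6 (electrophile), and loss of water leaves C6=C10 (alkyne hydration, then aldol condensation).
- 11 ⇐ acyclic farnesane diazoketone 9: the seven-membered ring closes first, electrophilic C1 onto C7 of the C6=C7 π bond, with the charge at C6 taken up by oxygen (carbenoid cyclopropanation of a silyl enol ether, then fragmentation).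
- 9 ⇐ isopropenyl ketone 5 + 3-methylbut-1-yne 6 ⇐ (S)-linalool 1, which supplies C1–C7 and the C3 stereocentre.
- Ring order: seven-membered, then five-membered.

Assumption: the presumed biogenesis is taken as the direct farnesyl cyclisation (C1→C7, then C6→C10, proton loss to the 4-ene); carbons are numbered C1–C11 as in farnesyl diphosphate in the notes; (S)-(+)-linalool of ≥95% ee is bought.

**Route**

Step 1
Reactants: 1 (S)-linalool
Product: 2 (3S)-3-[(tert-butyldimethylsilyl)oxy]-3,7-dimethylocta-1,6-diene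
Conditions: TBSOTf, 2,6-lutidine, CH2Cl2, 0 °C → rt
Reagents that add atoms: tert-butyldimethylsilyl triflate, CC(C)(C)[Si](C)(C)OS(=O)(=O)C(F)(F)F
Why: Silyl ether formation with a silyl triflate caps the hindered tertiary alcohol; the C3 stereocentre (S) comes from 1 and is not touched here or later.

Step 2
Reactants: 2 (3S)-3-[(tert-butyldimethylsilyl)oxy]-3,7-dimethylocta-1,6-diene
Product: 3 (3S)-3-[(tert-butyldimethylsilyl)oxy]-3,7-dimethyloct-6-en-2-one
Conditions: Pd(Quinox)Cl2 (5 mol%), AgSbF6 (12 mol%), aq. TBHP, CH2Cl2, 0 °C → rt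
Reagents that add atoms: tert-butyl hydroperoxide, CC(C)(C)OO
Why: Tsuji–Wacker oxidation in its Pd–Quinox/TBHP form oxidises only the monosubstituted alkene and gives the methyl ketone even next to an allylic oxygen, so C2 becomes the ketone and C1 its only enolisable neighbour.

Step 3
Reactants: 3 (3S)-3-[(tert-butyldimethylsilyl)oxy]-3,7-dimethyloct-6-en-2-one
Product: 5 (6S)-6-[(tert-butyldimethylsilyl)oxy]-2,6-dimethyloct-1-ene-3,7-dione, via allylic hydroperoxide 4 (not isolated)
Conditions: O2, TPP (cat.), hν, CH2Cl2, 0 °C; then Ac2O, pyridine, DMAP (cat.), 0 °C → rt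
Reagents that add atoms: dioxygen, O=O
Why: Schenck ene reaction of singlet oxygen followed by Kornblum–DeLaMare dehydration of the secondary allylic hydroperoxide gives the isopropenyl ketone (C6 ketone, C7=C8); the tertiary-hydroperoxide regioisomer formed alongside (about 1:1) cannot give an enone and is separated.

Step 4
Reactants: 5 (6S)-6-[(tert-butyldimethylsilyl)oxy]-2,6-dimethyloct-1-ene-3,7-dione; 6 3-methylbut-1-yne
Product: 7 (3S,6E)-3,6-bis[(tert-butyldimethylsilyl)oxy]-3,7,11-trimethyldodec-6-en-9-yn-2-one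
Conditions: 6, n-BuLi, THF, −78 °C; ZnBr2; then 5, TBSOTf, Et2O–THF, −40 °C
Reagents that add atoms: tert-butyldimethylsilyl triflate, CC(C)(C)[Si](C)(C)OS(=O)(=O)C(F)(F)F
Why: Silyl-triflate-promoted conjugate (Michael) addition of the alkynylzinc traps the C6 enolate regiospecifically as the tetrasubstituted silyl enol ether, and reaction through the favoured s-trans O-silylated enone puts OTBS cis to the C7 methyl (6E), the geometry that step 6 needs.

Step 5
Reactants: 7 (3S,6E)-3,6-bis[(tert-butyldimethylsilyl)oxy]-3,7,11-trimethyldodec-6-en-9-yn-2-one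
Product: 9 (3S,6E)-3,6-bis[(tert-butyldimethylsilyl)oxy]-1-diazo-3,7,11-trimethyldodec-6-en-9-yn-2-one, via trifluoroacetyl diketone 8 (not isolated)
Conditions: LiHMDS, THF, −78 °C; CF3CO2CH2CF3; then MsN3, Et3N, H2O, MeCN, rt
Reagents that add atoms: methanesulfonyl azide, CS(=O)(=O)N=[N+]=[N-] (the two nitrogen atoms of 9); 2,2,2-trifluoroethyl trifluoroacetate, O=C(OCC(F)(F)F)C(F)(F)F (the trifluoroacetyl group of 8 only)
Why: Danheiser detrifluoroacetylative diazo transfer works cleanly because the ketone can enolise only toward C1, C3 being quaternary and C6 masked as its enol ether.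

Step 6
Reactants: 9 (3S,6E)-3,6-bis[(tert-butyldimethylsilyl)oxy]-1-diazo-3,7,11-trimethyldodec-6-en-9-yn-2-one
Product: 11 (2R,5S)-5-[(tert-butyldimethylsilyl)oxy]-2,5-dimethyl-2-(4-methylpent-2-yn-1-yl)cycloheptane-1,4-dione, via siloxycyclopropane 10 (not isolated)
Conditions: Rh2(OAc)4 (1 mol%), CH2Cl2, rt, slow addition; then TBAF, AcOH, THF, −78 → 0 °C
Reagents that add atoms: none
Why: Intramolecular cyclopropanation of the enol ether by the rhodium carbenoid, then fluoride-triggered retro-aldol opening of the donor–acceptor siloxycyclopropane (C1–C6 cleavage), joins electrophilic C1 to C7 and returns the C6 ketone; the quaternary C7 is set R because the 6E enol ether reacts through the chair-like transition state with the C3 methyl pseudo-equatorial and the C3 OTBS pseudo-axial on the face away from the forming cyclopropane (predicted dr about 4:1, epimers separable).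

Step 7
Reactants: 11 (2R,5S)-5-[(tert-butyldimethylsilyl)oxy]-2,5-dimethyl-2-(4-methylpent-2-yn-1-yl)cycloheptane-1,4-dione
Product: 13 (6S,8aR)-6-[(tert-butyldimethylsilyl)oxy]-6,8a-dimethyl-3-(propan-2-yl)-4,5,6,8-tetrahydroazulene-2,7(1H,8aH)-dione, via triketone 12 (not isolated)
Conditions: Ph3PAuNTf2 (2 mol%), H2O, dioxane, 60 °C; then KOH, MeOH, 60 °C
Reagents that add atoms: water, O
Why: Carbonyl-assisted (5-exo-dig) gold-catalysed alkyne hydration puts the new ketone on C9, and in the intramolecular aldol condensation that follows only attack of C10 on C6 can dehydrate (the other aldols are bridged and reversible, and the quaternary C7 rules out furan formation), giving the C6=C10 cyclopentenone.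

Step 8
Reactants: 13 (6S,8aR)-6-[(tert-butyldimethylsilyl)oxy]-6,8a-dimethyl-3-(propan-2-yl)-4,5,6,8-tetrahydroazulene-2,7(1H,8aH)-dione
Product: 14 (2S,6S,8aR)-6-[(tert-butyldimethylsilyl)oxy]-2-hydroxy-6,8a-dimethyl-3-(propan-2-yl)-1,4,5,6,8,8a-hexahydroazulen-7(2H)-one
Conditions: (R)-Me-CBS (20 mol%), BH3·SMe2, THF, −30 °C; MeOH
Reagents that add atoms: none
Why: Corey–Bakshi–Shibata reduction with the (R)-catalyst delivers hydride to the enone carbonyl from the face opposite the angular methyl (catalyst and substrate matched), setting the carbinol carbon S with the hydroxyl cis to that methyl, while the other ketone, flanked by a quaternary carbon and a neopentyl CH2, is too hindered to react.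

Step 9
Reactants: 14 (2S,6S,8aR)-6-[(tert-butyldimethylsilyl)oxy]-2-hydroxy-6,8a-dimethyl-3-(propan-2-yl)-1,4,5,6,8,8a-hexahydroazulen-7(2H)-one
Product: 15 (2S,6S,8aR)-2,6-dihydroxy-6,8a-dimethyl-3-(propan-2-yl)-1,4,5,6,8,8a-hexahydroazulen-7(2H)-one
Conditions: TBAF, AcOH (1:1), THF, 0 → 40 °C
Reagents that add atoms: none
Why: Buffered fluoride desilylation frees the tertiary α-ketol without acid that would ionise the allylic alcohol or base that would trigger an α-ketol shift; no stereocentre is affected.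

Step 10
Reactants: 15 (2S,6S,8aR)-2,6-dihydroxy-6,8a-dimethyl-3-(propan-2-yl)-1,4,5,6,8,8a-hexahydroazulen-7(2H)-one; 16 angelic anhydride
Product: 17 (2S,6S,8aR)-6,8a-dimethyl-7-oxo-3-(propan-2-yl)-1,2,4,5,6,7,8,8a-octahydroazulene-2,6-diyl bis[(2Z)-2-methylbut-2-enoate]
Conditions: LiHMDS (2.1 equiv), THF, −78 °C; then 16 (3 equiv), −78 → 0 °C
Reagents that add atoms: none
Why: Acylation of the two lithium alkoxides by the anhydride, at low temperature and without a nucleophilic catalyst, esterifies the secondary and the tertiary oxygen with retention at carbon and without Z→E isomerisation of the angelate.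

**Compound list**

1 | (S)-linalool, (3S)-3,7-dimethylocta-1,6-dien-3-ol | C=C[C@@](C)(O)CCC=C(C)C | starting material
2 | (3S)-3-[(tert-butyldimethylsilyl)oxy]-3,7-dimethylocta-1,6-diene | C=C[C@@](C)(O[Si](C)(C)C(C)(C)C)CCC=C(C)C | intermediate
3 | (3S)-3-[(tert-butyldimethylsilyl)oxy]-3,7-dimethyloct-6-en-2-one | CC(=O)[C@@](C)(O[Si](C)(C)C(C)(C)C)CCC=C(C)C | intermediate
4 | (3S)-3-[(tert-butyldimethylsilyl)oxy]-6-hydroperoxy-3,7-dimethyloct-7-en-2-one (both C6 epimers) | CC(=O)[C@@](C)(O[Si](C)(C)C(C)(C)C)CCC(OO)C(C)=C | intermediate (not isolated)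
5 | (6S)-6-[(tert-butyldimethylsilyl)oxy]-2,6-dimethyloct-1-ene-3,7-dione | CC(=O)[C@@](C)(O[Si](C)(C)C(C)(C)C)CCC(=O)C(C)=C | intermediate
6 | 3-methylbut-1-yne | CC(C)C#C | starting material
7 | (3S,6E)-3,6-bis[(tert-butyldimethylsilyl)oxy]-3,7,11-trimethyldodec-6-en-9-yn-2-one | CC(=O)[C@@](C)(O[Si](C)(C)C(C)(C)C)CC/C(O[Si](C)(C)C(C)(C)C)=C(/C)CC#CC(C)C | intermediate
8 | (5S,8E)-5,8-bis[(tert-butyldimethylsilyl)oxy]-1,1,1-trifluoro-5,9,13-trimethyltetradec-8-en-11-yne-2,4-dione | O=C(CC(=O)[C@@](C)(O[Si](C)(C)C(C)(C)C)CC/C(O[Si](C)(C)C(C)(C)C)=C(/C)CC#CC(C)C)C(F)(F)F | intermediate (not isolated)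
9 | (3S,6E)-3,6-bis[(tert-butyldimethylsilyl)oxy]-1-diazo-3,7,11-trimethyldodec-6-en-9-yn-2-one | [N-]=[N+]=CC(=O)[C@@](C)(O[Si](C)(C)C(C)(C)C)CC/C(O[Si](C)(C)C(C)(C)C)=C(/C)CC#CC(C)C | intermediate
10 | (1S,3S,6R,7R)-3,6-bis[(tert-butyldimethylsilyl)oxy]-3,7-dimethyl-7-(4-methylpent-2-yn-1-yl)bicyclo[4.1.0]heptan-2-one | O=C1[C@@](C)(O[Si](C)(C)C(C)(C)C)CC[C@@]2(O[Si](C)(C)C(C)(C)C)[C@@H]1[C@@]2(C)CC#CC(C)C | intermediate (not isolated)
11 | (2R,5S)-5-[(tert-butyldimethylsilyl)oxy]-2,5-dimethyl-2-(4-methylpent-2-yn-1-yl)cycloheptane-1,4-dione | O=C1[C@@](C)(O[Si](C)(C)C(C)(C)C)CCC(=O)[C@](C)(CC#CC(C)C)C1 | intermediate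
12 | (2R,5S)-5-[(tert-butyldimethylsilyl)oxy]-2,5-dimethyl-2-(4-methyl-2-oxopentyl)cycloheptane-1,4-dione | O=C1[C@@](C)(O[Si](C)(C)C(C)(C)C)CCC(=O)[C@](C)(CC(=O)CC(C)C)C1 | intermediate (not isolated)
13 | (6S,8aR)-6-[(tert-butyldimethylsilyl)oxy]-6,8a-dimethyl-3-(propan-2-yl)-4,5,6,8-tetrahydroazulene-2,7(1H,8aH)-dione | O=C1C[C@]2(C)CC(=O)[C@@](C)(O[Si](C)(C)C(C)(C)C)CCC2=C1C(C)C | intermediate
14 | (2S,6S,8aR)-6-[(tert-butyldimethylsilyl)oxy]-2-hydroxy-6,8a-dimethyl-3-(propan-2-yl)-1,4,5,6,8,8a-hexahydroazulen-7(2H)-one | O[C@H]1C[C@]2(C)CC(=O)[C@@](C)(O[Si](C)(C)C(C)(C)C)CCC2=C1C(C)C | intermediate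
15 | (2S,6S,8aR)-2,6-dihydroxy-6,8a-dimethyl-3-(propan-2-yl)-1,4,5,6,8,8a-hexahydroazulen-7(2H)-one | O[C@H]1C[C@]2(C)CC(=O)[C@@](C)(O)CCC2=C1C(C)C | intermediate
16 | angelic anhydride, (2Z)-2-methylbut-2-enoic anhydride | C/C=C(/C)C(=O)OC(=O)/C(C)=C\C | starting material
17 | (2S,6S,8aR)-6,8a-dimethyl-7-oxo-3-(propan-2-yl)-1,2,4,5,6,7,8,8a-octahydroazulene-2,6-diyl bis[(2Z)-2-methylbut-2-enoate] | C/C=C(/C)C(=O)O[C@H]1C[C@]2(C)CC(=O)[C@@](C)(OC(=O)/C(C)=C\C)CCC2=C1C(C)C | target

**Totals**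
Total step count: 10. Longest linear sequence: 10 steps (1 → 17); 6 and 16 are bought.

**Steps most likely to fail, each with a fallback**

Step 6 (carbenoid ring closure; risks are C–H insertion at C5, carbene dimer, and a poor C7 ratio). The fallback sets out from 7 and comes back at 11, and replaces the carbenoid by a polar enolate alkylation. Compound 7 is deprotonated at C1 (LiHMDS, THF, −78 °C) and chlorinated with N-chlorosuccinimide to give (3S,6E)-3,6-bis[(tert-butyldimethylsilyl)oxy]-1-chloro-3,7,11-trimethyldodec-6-en-9-yn-2-one F1. Anhydrous TBAF with catalytic NaI (THF, −40 → 0 °C) then unmasks the C6 enolate regiospecifically from the enol ether, and this enolate closes the seven-membered ring by SN2 displacement at C1 to give 11. The C7 epimers are separated at 11.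

Step 4 (conjugate alkynylation; risks are 1,2-addition and the wrong enol ether geometry, which would invert C7). The fallback sets out from 3 and comes back at 7, and fixes the geometry through a cyclic hydrosilylation instead of an open conjugate addition. Ozonolysis of 3 (O3, CH2Cl2–MeOH, −78 °C; Me2S) gives (4S)-4-[(tert-butyldimethylsilyl)oxy]-4-methyl-5-oxohexanal F2. Separately, 6 is converted to its Grignard reagent (EtMgBr) and coupled with 2,3-dibromopropene (CuBr cat.) to 2-bromo-6-methylhept-1-en-4-yne F3. Nozaki–Hiyama–Kishi coupling of F3 with F2 (CrCl2, NiCl2 cat., DMF; aldehyde-selective) gives (3S)-3-[(tert-butyldimethylsilyl)oxy]-6-hydroxy-3,11-dimethyl-7-methylidenedodec-9-yn-2-one F4. Dess–Martin oxidation gives (3S)-3-[(tert-butyldimethylsilyl)oxy]-3,11-dimethyl-7-methylidenedodec-9-yne-2,6-dione F5. Rhodium-catalysed 1,4-hydrosilylation of F5 with t-BuMe2SiH ((Ph3P)3RhCl, toluene, 50 °C) proceeds through the s-cis enone and places the silyloxy group cis to the newly formed methyl, which is 7 with the 6E geometry.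

Step 10 (double angeloylation; risks are a sluggish tertiary alkoxide and angelate-to-tiglate isomerisation). The fallback sets out from 15 and comes back at 17, and builds the Z double bonds on the molecule instead of transferring them. Both hydroxyls of 15 are acylated with 2-[bis(2,2,2-trifluoroethoxy)phosphoryl]propanoyl chloride (pyridine, DMAP, CH2Cl2, 40 °C; no alkene to isomerise at this stage) to give the 2,6-bis{2-[bis(2,2,2-trifluoroethoxy)phosphoryl]propanoate} of 15 F6. A double Still–Gennari olefination (KHMDS, 18-crown-6, THF, −78 °C; acetaldehyde) then forms both (Z)-2-methylbut-2-enoates and gives 17.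

**Further compounds**

F1 | step 6 | (3S,6E)-3,6-bis[(tert-butyldimethylsilyl)oxy]-1-chloro-3,7,11-trimethyldodec-6-en-9-yn-2-one | ClCC(=O)[C@@](C)(O[Si](C)(C)C(C)(C)C)CC/C(O[Si](C)(C)C(C)(C)C)=C(/C)CC#CC(C)C
F2 | step 4 | (4S)-4-[(tert-butyldimethylsilyl)oxy]-4-methyl-5-oxohexanal | CC(=O)[C@@](C)(O[Si](C)(C)C(C)(C)C)CCC=O
F3 | step 4 | 2-bromo-6-methylhept-1-en-4-yne | C=C(Br)CC#CC(C)C
F4 | step 4 | (3S)-3-[(tert-butyldimethylsilyl)oxy]-6-hydroxy-3,11-dimethyl-7-methylidenedodec-9-yn-2-one (both C6 epimers) | CC(=O)[C@@](C)(O[Si](C)(C)C(C)(C)C)CCC(O)C(=C)CC#CC(C)C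
F5 | step 4 | (3S)-3-[(tert-butyldimethylsilyl)oxy]-3,11-dimethyl-7-methylidenedodec-9-yne-2,6-dione | CC(=O)[C@@](C)(O[Si](C)(C)C(C)(C)C)CCC(=O)C(=C)CC#CC(C)C
F6 | step 10 | (2S,6S,8aR)-6,8a-dimethyl-7-oxo-3-(propan-2-yl)-1,2,4,5,6,7,8,8a-octahydroazulene-2,6-diyl bis{2-[bis(2,2,2-trifluoroethoxy)phosphoryl]propanoate} (phosphonate α-carbons unspecified) | O=C(C(C)P(=O)(OCC(F)(F)F)OCC(F)(F)F)O[C@H]1C[C@]2(C)CC(=O)[C@@](C)(OC(=O)C(C)P(=O)(OCC(F)(F)F)OCC(F)(F)F)CCC2=C1C(C)C
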